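# Route to (2R,3R)-6-geranyl-5-O-methylaromadendrin (CNP0177937.1) by Claisen folding of a geranylated triketo ester

Throughout, geranyl = (2E)-3,7-dimethylocta-2,6-dien-1-yl. Flavanone numbering is used for the target (O1, C2, C3, C4, C4a, C5–C8, C8a), and primed numbers for the aroyl ring of the chalcones (C1′ = C4a, C2′ = C5, C3′ = C6, C4′ = C7, C5′ = C8, C6′ = C8a).

## Analysis of the target

Target 16 is a dihydroflavonol: ring A (C4a, C5–C8, C8a) is fused to the dihydropyranone ring C (O1, C2, C3, C4), and ring B, a 4-hydroxyphenyl group, sits on C2. The two stereocentres are adjacent: C2 (R, aryl) and C3 (R, hydroxyl), which is the 2,3-trans arrangement with both substituents equatorial. Ring A is fully differentiated: methoxy on C5, geranyl on C6, free hydroxyl on C7, hydrogen on C8 and the ring ether oxygen on C8a. The sensitive parts are the two trisubstituted geranyl alkenes (electrophilic oxidants; protic acid, which can add the C7 hydroxyl across the nearer alkene) and the α-hydroxy-β-aryloxy ketone (base opens ring C by retro-oxa-Michael reaction and epimerises C2). The difficulty is twofold: geranyl must be on C6 and not C8, with methyl on the C5 oxygen only, and C2/C3 must be set without any reagent that touches the geranyl alkenes. The strategy rests on the fact that the oxygenated carbons C5, C7 and C8a alternate with C4a, C6 and C8, and that C4a carries the C4 carbonyl. Ring A is therefore an acylphloroglucinol, that is, a linear poly-β-carbonyl chain folded by C-acylation at C4a–C5. In that chain the C6 carbon is the only one flanked by an ester and a ketone, so geranyl can be placed there before the ring exists.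

## Retrosynthetic reasoning

**16 ⇒ 14 (through 15).** The O1–C2 bond is cut. C2 is benzylic and para to the ring B oxygen, so in the forward sense it is the epoxide carbon that a phenol opens most easily. This cut merges both stereocentres into one trans-epoxide and keeps C4 at the ketone level. A cut at C2–C3 or C3–C4 would separate the stereocentres and require each to be set on its own. The forward step has to free the C8a oxygen (15 is the epoxide with free phenols) and close ring C in the 6-endo sense without disturbing C3.

**14 ⇒ 13.** Removing the epoxide oxygen gives the E-enone 13. This is the only electron-poor alkene in the molecule, so a nucleophilic oxidant can distinguish it from the two electron-rich geranyl alkenes. The forward reaction must also select the enone face that gives R configuration at the carbonyl-bound carbon (future C3).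

**13 ⇒ 12 ⇒ 11.** The O–methyl bond at the future C5 oxygen and the acetal bonds at the future C7 and C8a oxygens are cut, leading to triphenol 11. The forward order follows reactivity: the oxygen para to the carbonyl and the less hindered ortho oxygen are protected first (12). The remaining ortho hydroxyl, wedged between acyl and geranyl, is then the only one left to methylate (13). The gain is that 11 needs no regiochemical information beyond the position of geranyl.

**11 ⇒ 9 (through 10).** Ring A is opened at C4a–C5 by a retro-Claisen cut. This unrolls the ring into chain 9, whose parts map onto the target as follows: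
- the methyl ester carbon is the future C5;
- the ester α-carbon, already carrying geranyl, is the future C6;
- the two inner ketones are the future C7 and C8a;
- the methylene between two ketones is the future C4a;
- the cinnamoyl terminus is the future C4, C3, C2 and ring B.

A cut at the aryl–acyl bond C4a–C4 would lead to a geranylphloroglucinol in which two ring positions compete for acylation. Here the chain fixes the position. The forward step must form a six-membered ring by C-acylation; 10 is the non-aromatic triketone that tautomerises to 11.

**9 ⇒ 5 + 8.** The future C4a–C4 bond is cut. This is the bond that the terminal carbon of a polyanion of 5 can form, and it brings in ring B with its double bond in one piece. Amide 8 is chosen as acyl donor because its adduct does not collapse before the quench.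

**5 ⇒ 3 + 4, and 3 ⇒ 1 + 2.** The future C8–C8a bond is cut (acylation of the dianion of 3 at its terminal carbon by 4), then the C6–geranyl bond (alkylation of 1 by 2). Geranyl has to go on first: in 1 the carbon between ester and ketone is the only acidic position, whereas in 5 or 9 a methylene between two ketones would be alkylated instead.

**8 ⇒ 7 ⇒ 6.** These are functional group changes on commercial 6: amide formation, then protection of the phenol as an acetal that survives strong base and is removed at the end together with those on ring A.

## Alternatives that were turned down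

**Alternative 1:** The C2–C3 and C3–O bonds are disconnected. In the forward key step the ring A diazoketone A2 is decomposed by Rh2(OAc)4, water A4 adds to the rhodium carbenoid, and the resulting oxonium ylide (an enol) is trapped by aldehyde A3 under a chiral phosphoric acid. This gives the open-chain diol A1.
- For it: it is convergent, sets both carbinol centres in one catalytic step, and needs no oxidant near the geranyl alkenes. On the last point it is stronger than the chosen route.
- Against it: A2 requires a separately made, fully differentiated and geranylated ring A acid, so the ring A regiochemistry is postponed, not solved.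
- Against it: a carbenoid flanked by two ortho alkoxy groups can form five-membered oxonium ylides or insert into the O–CH bonds, giving benzofuranones, and it can cyclopropanate the geranyl alkenes.
- Against it: A1 is acyclic. Closing O1–C2 needs substitution at the benzylic carbinol with retention, which in practice means ionisation, so the benzylic centre set in the key step is set again and only C3 is transferred. Two silyl ethers and an acetal remain to be removed.
- Comparison: the chosen route also relies on C3 alone, but obtains ring A, the C4 carbonyl and the C4–C2 chain from one folding step of a chain made from C4 and C2 units, in fewer steps.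

**Alternative 2:** The C3–C4 and O1–C2 bonds of ring C are disconnected. In the forward key step salicylaldehyde A6, trimethyl orthoformate A7 and enol acetate A8 combine under a chiral phosphoric acid in a formal [4+2] reaction of an ortho-quinone-methide-type oxocarbenium ion. This gives chroman A5.
- For it: ring C is closed with the 2,3-trans relationship in a single operation, and the chalcone–flavanone equilibrium is avoided. On ring C construction it is stronger than the chosen route.
- Against it: C4 arrives as a methyl ether and must be taken to the ketone. That needs a benzylic oxidation or an ionisation beside a geranyl group whose CH2 is both benzylic and allylic, on a very electron-rich ring, and the 3-acyloxy-4-alkoxychroman tends to eliminate to flavene-type cations.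
- Against it: A6 again requires the differentiated, geranylated ring A to be built separately, and face selection at a hexasubstituted oxocarbenium ion with an ortho methoxy group is uncertain.
- Comparison: in the chosen route C4 is a ketone from the start, because it is one of the chain carbonyls, and ring A needs no separate synthesis.

**Alternative 3:** Four ring A bonds are disconnected (C8a–C8, C6–C7, C5–C6, C4a–C8a). In the forward key step diazo enone A10 is irradiated and undergoes photo-Wolff rearrangement to a vinylketene, which adds siloxyalkyne A11 in a [2+2] reaction. Ring opening and 6π electrocyclisation of the cyclobutenone then give phenol A9.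
- For it: the three ring A oxygens are differentiated by construction (methyl ether, silyl ether, free phenol) and geranyl is placed unambiguously. Here it is clearly stronger than the chosen route, which separates two ortho phenols by sterics.
- Against it: the key step makes ring A only. The C4a–C4 bond, ring C and both stereocentres are all still to come.
- Against it: acylation of A9 must choose between two positions ortho to the free hydroxyl.
- Against it: A10, with geranyl on the diazo carbon, takes several steps to make, and its ketene or carbene can be intercepted by the geranyl alkenes. A11 is a sensitive reagent.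
- Comparison: after A9 the endgame (chalcone, epoxide, ring closure) is the same as here, so the route is longer. The chosen folding delivers ring A with the cinnamoyl chain already attached, and pays for the missing O-differentiation with two protection steps.

Key step: step 6

## Route

Remark on the chemistry: the SMILES is read as (2R,3R), the 2,3-trans dihydroflavonol. Compounds 3, 5 and 9 are racemic at the geranyl-bearing carbon, which becomes aromatic C6 in step 6. Poly-L-leucine, N-methoxy-N-methylacetamide and Mg(OMe)2 in methanol are taken to be commercially available.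

Step 1
Reactants: 1 methyl acetoacetate; 2 geranyl bromide [(2E)-1-bromo-3,7-dimethylocta-2,6-diene]
Product: 3 methyl (4E)-2-acetyl-5,9-dimethyldeca-4,8-dienoate (methyl 2-geranylacetoacetate; racemic)
Conditions: NaH, THF, 0 °C; then 2, 0 °C to rt (1 in excess)
Reagents that add atoms: none
Why: Acetoacetic ester alkylation: the stabilised sodium enolate is C-alkylated by the primary allylic bromide in an SN2 reaction; an excess of 1 suppresses dialkylation and the E alkene of 2 is not touched.

Step 2
Reactants: 3 methyl 2-geranylacetoacetate; 4 N-methoxy-N-methylacetamide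
Product: 5 methyl 2-geranyl-3,5-dioxohexanoate (racemic; enol tautomers)
Conditions: LiN(iPr)2 (2.2 equiv), THF, −78 to 0 °C; then 4, −78 to 0 °C; AcOH quench
Reagents that add atoms: none
Why: The 2,4-dianion of a 2-alkylacetoacetate reacts at its terminal carbon (dianion γ-acylation); the Weinreb amide gives a chelated tetrahedral adduct, so acylation stops at the ketone and the acidic diketone appears only on quenching.

Step 3
Reactants: 6 (E)-4-hydroxycinnamic acid
Product: 7 (2E)-3-(4-hydroxyphenyl)-N-methoxy-N-methylprop-2-enamide
Conditions: MeNHOMe·HCl, EDC·HCl, 1-hydroxybenzotriazole (cat.), iPr2NEt, DMF, 0 °C to rt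
Reagents that add atoms: N,O-dimethylhydroxylamine hydrochloride, CNOC.Cl
Why: Carbodiimide amide coupling; the amine is far more nucleophilic than the phenol towards the active ester, and the E alkene is retained.

Step 4
Reactants: 7 (2E)-3-(4-hydroxyphenyl)-N-methoxy-N-methylprop-2-enamide
Product: 8 (2E)-N-methoxy-3-[4-(methoxymethoxy)phenyl]-N-methylprop-2-enamide
Conditions: MOMCl, iPr2NEt, CH2Cl2, 0 °C to rt
Reagents that add atoms: chloromethyl methyl ether, COCCl
Why: Williamson-type O-alkylation of the phenol by the hard α-chloro ether; the resulting acetal withstands the amide base and the alkoxide of steps 5 and 6 and is removed in step 10 with the ring A acetals.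

Step 5
Reactants: 5 methyl 2-geranyl-3,5-dioxohexanoate; 8 (2E)-N-methoxy-3-[4-(methoxymethoxy)phenyl]-N-methylprop-2-enamide
Product: 9 methyl (8E)-2-geranyl-9-[4-(methoxymethoxy)phenyl]-3,5,7-trioxonon-8-enoate (racemic; enol tautomers)
Conditions: 5, LiN(iPr)2 (3.3 equiv), THF, −78 to 0 °C; then 8, −78 to −20 °C; AcOH, −78 °C; cold buffered work-up, used without delay
Reagents that add atoms: none
Why: Weinreb ketone synthesis with a polyketide trianion: the terminal carbanion of the 3,5-diketo ester is its least delocalised and most nucleophilic site and adds 1,2 to the amide carbonyl; the chelated adduct holds until the quench, so there is no over-addition and no proton transfer from the product.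

Step 6
Reactants: 9 methyl (8E)-2-geranyl-9-[4-(methoxymethoxy)phenyl]-3,5,7-trioxonon-8-enoate
Product: 11 (2E)-1-(3-geranyl-2,4,6-trihydroxyphenyl)-3-[4-(methoxymethoxy)phenyl]prop-2-en-1-one, via cyclohexane-1,3,5-trione tautomer 10 (not isolated)
Conditions: Mg(OMe)2 (5 equiv), MeOH, rt to 45 °C; then cold 0.5 M HCl to pH 4, EtOAc, 0 °C; used directly
Reagents that add atoms: none
Why: Mg(OMe)2 turns 9 into a polyenolate in which magnesium bridges the oxygens of the 3,5- and 5,7-dicarbonyl units; the carbon between the C5 and C7 carbonyls of the chain (future C4a) adds to the ester carbonyl (future C5), the ester alkoxide is expelled, and triketone 10 enolises to the aromatic acylphloroglucinol 11. The closest known reaction type is the base-mediated Claisen cyclisation of 3,5,7-triketo esters to acylphloroglucinols, the laboratory counterpart of chalcone-synthase folding. Ring A closes in a 6-exo-trig (enol-exo) mode at the ester carbon, forming the C4a–C5 bond. No stereocentre is formed; the racemic chain carbon C2 becomes aromatic C6. The step needs C-acylation to win over the aldol mode (chain C2 onto C7), over O-acylation to a 4-hydroxy-2-pyrone and over conjugate addition to the styryl ketone. The aldol adduct would carry a quaternary geranyl-bearing carbon, cannot aromatise and should revert; a pyrone is reopened by the alkoxide; and chelation keeps the 5,7-diketone as an enolate, which lowers the acceptor character of the enone and brings the nucleophilic carbon within reach of the ester. Aromatisation to the magnesium phenoxide makes the desired path irreversible, and as the polyphenoxide the chalcone does not close to a flavanone until it is neutralised, hence the cold, quick work-up.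

Step 7
Reactants: 11 (2E)-1-(3-geranyl-2,4,6-trihydroxyphenyl)-3-[4-(methoxymethoxy)phenyl]prop-2-en-1-one
Product: 12 (2E)-1-[3-geranyl-2-hydroxy-4,6-bis(methoxymethoxy)phenyl]-3-[4-(methoxymethoxy)phenyl]prop-2-en-1-one
Conditions: MOMCl (2.2 equiv), iPr2NEt, CH2Cl2, 0 °C
Reagents that add atoms: chloromethyl methyl ether, COCCl
Why: Williamson-type O-alkylation: the C4′ hydroxyl (para to the carbonyl, not chelated, most acidic) reacts first; of the two chelated ortho hydroxyls the one at C6′, flanked only by C–H, is more accessible than the one at C2′ between acyl and geranyl, the same pattern as the 4,6-bis-protection of phloroacetophenones. The hard electrophile favours O- over C-alkylation, and the aprotic, weakly basic medium disfavours flavanone formation.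

Step 8
Reactants: 12 (2E)-1-[3-geranyl-2-hydroxy-4,6-bis(methoxymethoxy)phenyl]-3-[4-(methoxymethoxy)phenyl]prop-2-en-1-one
Product: 13 (2E)-1-[3-geranyl-2-methoxy-4,6-bis(methoxymethoxy)phenyl]-3-[4-(methoxymethoxy)phenyl]prop-2-en-1-one
Conditions: MeI, K2CO3, DMF, rt to 40 °C
Reagents that add atoms: iodomethane, CI
Why: Williamson methylation of the only remaining phenol; any oxa-Michael closure of the phenoxide onto the enone is reversible under base, whereas methylation is not, so the material should funnel to the methyl ether.

Step 9
Reactants: 13 (2E)-1-[3-geranyl-2-methoxy-4,6-bis(methoxymethoxy)phenyl]-3-[4-(methoxymethoxy)phenyl]prop-2-en-1-one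
Product: 14 [3-geranyl-2-methoxy-4,6-bis(methoxymethoxy)phenyl]{(2R,3S)-3-[4-(methoxymethoxy)phenyl]oxiran-2-yl}methanone
Conditions: poly-L-leucine, urea–H2O2, 1,8-diazabicyclo[5.4.0]undec-7-ene (DBU), THF, rt
Reagents that add atoms: urea–hydrogen peroxide, NC(N)=O.OO
Why: Juliá–Colonna epoxidation, a Weitz–Scheffer-type nucleophilic epoxidation: hydroperoxide adds to the enone β-carbon inside the helical poly-L-leucine, whose terminal amide N–H groups bind the peroxide and enolate and select the face that gives the (2R,3S)-epoxide, as for chalcone itself. The trans geometry follows from the E enone, and a nucleophilic oxidant leaves the electron-rich geranyl alkenes alone.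

Step 10
Reactants: 14 [3-geranyl-2-methoxy-4,6-bis(methoxymethoxy)phenyl]{(2R,3S)-3-[4-(methoxymethoxy)phenyl]oxiran-2-yl}methanone
Product: 16 (2R,3R)-6-geranyl-3,7-dihydroxy-2-(4-hydroxyphenyl)-5-methoxy-2,3-dihydro-4H-chromen-4-one, via free triphenol epoxide 15 (not isolated)
Conditions: 3 M aq HCl–MeOH–THF, 40 °C, short reaction time
Reagents that add atoms: none
Why: Acid-catalysed acetal exchange removes the three methoxymethyl groups, and the freed C6′ hydroxyl opens the protonated epoxide at the benzylic carbon, which is activated by the 4-oxyaryl group, in a 6-endo closure (the classical chalcone-epoxide route to dihydroflavonols). C3 keeps the R configuration of the epoxide α-carbon; C2 is set by backside attack, or, if the benzylic carbon ionises or is first captured by solvent, by the preference for the 2,3-trans diequatorial ring under control of C3, so both paths lead to (2R,3R).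

## Compound list

1 | methyl acetoacetate | COC(=O)CC(C)=O | starting material
2 | geranyl bromide | BrC/C=C(\C)CCC=C(C)C | starting material
3 | methyl (4E)-2-acetyl-5,9-dimethyldeca-4,8-dienoate (racemic) | COC(=O)C(C/C=C(\C)CCC=C(C)C)C(C)=O | intermediate
4 | N-methoxy-N-methylacetamide | CON(C)C(C)=O | starting material
5 | methyl 2-geranyl-3,5-dioxohexanoate (racemic) | COC(=O)C(C/C=C(\C)CCC=C(C)C)C(=O)CC(C)=O | intermediate
6 | (E)-4-hydroxycinnamic acid | OC(=O)/C=C/c1ccc(O)cc1 | starting material
7 | (2E)-3-(4-hydroxyphenyl)-N-methoxy-N-methylprop-2-enamide | CON(C)C(=O)/C=C/c1ccc(O)cc1 | intermediate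
8 | (2E)-N-methoxy-3-[4-(methoxymethoxy)phenyl]-N-methylprop-2-enamide | CON(C)C(=O)/C=C/c1ccc(OCOC)cc1 | intermediate
9 | methyl (8E)-2-geranyl-9-[4-(methoxymethoxy)phenyl]-3,5,7-trioxonon-8-enoate (racemic) | COC(=O)C(C/C=C(\C)CCC=C(C)C)C(=O)CC(=O)CC(=O)/C=C/c1ccc(OCOC)cc1 | intermediate
10 | 2-{(2E)-3-[4-(methoxymethoxy)phenyl]prop-2-enoyl}-4-geranylcyclohexane-1,3,5-trione (stereoisomers and enol forms) | O=C1CC(=O)C(C/C=C(\C)CCC=C(C)C)C(=O)C1C(=O)/C=C/c1ccc(OCOC)cc1 | intermediate
11 | (2E)-1-(3-geranyl-2,4,6-trihydroxyphenyl)-3-[4-(methoxymethoxy)phenyl]prop-2-en-1-one | Oc1cc(O)c(C(=O)/C=C/c2ccc(OCOC)cc2)c(O)c1C/C=C(\C)CCC=C(C)C | intermediate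
12 | (2E)-1-[3-geranyl-2-hydroxy-4,6-bis(methoxymethoxy)phenyl]-3-[4-(methoxymethoxy)phenyl]prop-2-en-1-one | COCOc1cc(OCOC)c(C(=O)/C=C/c2ccc(OCOC)cc2)c(O)c1C/C=C(\C)CCC=C(C)C | intermediate
13 | (2E)-1-[3-geranyl-2-methoxy-4,6-bis(methoxymethoxy)phenyl]-3-[4-(methoxymethoxy)phenyl]prop-2-en-1-one | COCOc1cc(OCOC)c(C(=O)/C=C/c2ccc(OCOC)cc2)c(OC)c1C/C=C(\C)CCC=C(C)C | intermediate
14 | [3-geranyl-2-methoxy-4,6-bis(methoxymethoxy)phenyl]{(2R,3S)-3-[4-(methoxymethoxy)phenyl]oxiran-2-yl}methanone | COCOc1cc(OCOC)c(C(=O)[C@@H]2O[C@H]2c2ccc(OCOC)cc2)c(OC)c1C/C=C(\C)CCC=C(C)C | intermediate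
15 | (3-geranyl-4,6-dihydroxy-2-methoxyphenyl)[(2R,3S)-3-(4-hydroxyphenyl)oxiran-2-yl]methanone | COc1c(C/C=C(\C)CCC=C(C)C)c(O)cc(O)c1C(=O)[C@@H]1O[C@H]1c1ccc(O)cc1 | intermediate
16 | (2R,3R)-6-geranyl-3,7-dihydroxy-2-(4-hydroxyphenyl)-5-methoxy-2,3-dihydro-4H-chromen-4-one | COc1c(C/C=C(\C)CCC=C(C)C)c(O)cc2c1C(=O)[C@H](O)[C@@H](c1ccc(O)cc1)O2 | target

## Step count and risk

Total: 10 steps. Longest linear sequence: 8 steps (1, 2, 5, 6, 7, 8, 9, 10). The amide branch (3, 4) joins at step 5 and is equally long.

**Step 6 (key step).**
- What may go wrong: the polyenolate may be diverted into lactonisation or into conjugate addition of a chain carbanion or of alkoxide to the styryl ketone. After ring formation, the chalcone may close to flavanones through either ortho oxygen during neutralisation.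
- Fallback: take the Michael acceptor out of the folding step, setting out from 5 and returning at 13.
 - The trianion of 5 (LiN(iPr)2, THF) is acylated with 4 to give methyl 2-geranyl-3,5,7-trioxooctanoate F1.
 - Mg(OMe)2 in methanol folds F1 by the same Claisen mode to 1-(3-geranyl-2,4,6-trihydroxyphenyl)ethan-1-one F2.
 - MOMCl with iPr2NEt gives 1-[3-geranyl-2-hydroxy-4,6-bis(methoxymethoxy)phenyl]ethan-1-one F3.
 - MeI with K2CO3 gives 1-[3-geranyl-2-methoxy-4,6-bis(methoxymethoxy)phenyl]ethan-1-one F4.
 - Claisen–Schmidt condensation of F4 with purchased 4-(methoxymethoxy)benzaldehyde F5 (KOH, EtOH) gives 13.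
- The polyketide folding is kept, but the enone is built after aromatisation.

**Step 7.**
- What may go wrong: discrimination between the two chelated ortho hydroxyls may be insufficient, with alkylation at the geranyl-flanked oxygen or over-alkylation. Base-induced ring closure to flavanones may also occur.
- Fallback: amplify the steric difference with a bulky silyl group and exchange it later, setting out from 11 and returning at 13.
 - Triisopropylsilyl triflate with 2,6-lutidine (CH2Cl2, −78 °C) should give (2E)-1-{3-geranyl-2-hydroxy-4,6-bis[(triisopropylsilyl)oxy]phenyl}-3-[4-(methoxymethoxy)phenyl]prop-2-en-1-one F6.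
 - MeI with K2CO3 in acetone gives the 2-methoxy compound (2E)-1-{3-geranyl-2-methoxy-4,6-bis[(triisopropylsilyl)oxy]phenyl}-3-[4-(methoxymethoxy)phenyl]prop-2-en-1-one F7.
 - Buffered fluoride (Bu4NF, AcOH, THF, 0 °C) gives (2E)-1-(3-geranyl-4,6-dihydroxy-2-methoxyphenyl)-3-[4-(methoxymethoxy)phenyl]prop-2-en-1-one F8.
 - MOMCl with NaH in DMF at 0 °C converts F8 into 13.

**Step 9.**
- What may go wrong: conversion may be slow or face selection poor, because the doubly ortho-substituted aroyl group is twisted out of the enone plane and may not fit the polypeptide.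
- Fallback: give up catalytic induction and resolve, setting out from 13 and returning at 14.
 - Weitz–Scheffer epoxidation with t-BuOOH and DBU in THF gives the racemic trans-epoxide F9.
 - Preparative chromatography on a cellulose or amylose carbamate chiral stationary phase separates 14 from its (2S,3R)-enantiomer F10, which is discarded.

**Step 10.**
- What may go wrong: methanol may capture the benzylic carbon before the C6′ oxygen is free, followed by 5-exo closure at the α-carbon or formation of the 2,3-cis isomer. Acid may also add the C7 hydroxyl across the nearer geranyl alkene.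
- Fallback: a staged sulfur relay that separates epoxide opening, deprotection and ring closure, setting out from 14 and returning at 16.
 - Benzyl mercaptan with catalytic SnCl4 (CH2Cl2, −20 °C) opens the epoxide at the benzylic carbon to (2S)-3-(benzylsulfanyl)-1-[3-geranyl-2-methoxy-4,6-bis(methoxymethoxy)phenyl]-2-hydroxy-3-[4-(methoxymethoxy)phenyl]propan-1-one F10a, relabelled here as F11 (mixture at the sulfur-bearing carbon).
 - Dilute HCl in methanol at rt removes the acetals to give (2S)-3-(benzylsulfanyl)-1-(3-geranyl-4,6-dihydroxy-2-methoxyphenyl)-2-hydroxy-3-(4-hydroxyphenyl)propan-1-one F12. The thioether is stable to acid, so this can be done at lower temperature.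
 - AgBF4 in CH2Cl2 at 0 °C activates sulfur, and the C6′ hydroxyl closes ring C trans to the C3 hydroxyl, giving 16.

**Step 5.**
- What may go wrong: polyanion formation at the hindered ester α-carbon may be incomplete, and proton transfer, conjugate addition to the cinnamamide or premature cyclisation of 9 during work-up may occur.
- Fallback: replace the acylation by an aldol addition and an oxidation, setting out from 8 and 5 and returning at 9.
 - iBu2AlH (THF, −78 °C) reduces 8 to (2E)-3-[4-(methoxymethoxy)phenyl]prop-2-enal F13.
 - The trianion of 5 adds to F13 at −78 °C to give methyl (8E)-2-geranyl-7-hydroxy-9-[4-(methoxymethoxy)phenyl]-3,5-dioxonon-8-enoate F14.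
 - MnO2 in CH2Cl2 oxidises the allylic alcohol of F14 to 9.

## Further compounds

F1 | step 6 | methyl 2-geranyl-3,5,7-trioxooctanoate (racemic) | COC(=O)C(C/C=C(\C)CCC=C(C)C)C(=O)CC(=O)CC(C)=O
F2 | step 6 | 1-(3-geranyl-2,4,6-trihydroxyphenyl)ethan-1-one | CC(=O)c1c(O)cc(O)c(C/C=C(\C)CCC=C(C)C)c1O
F3 | step 6 | 1-[3-geranyl-2-hydroxy-4,6-bis(methoxymethoxy)phenyl]ethan-1-one | CC(=O)c1c(OCOC)cc(OCOC)c(C/C=C(\C)CCC=C(C)C)c1O
F4 | step 6 | 1-[3-geranyl-2-methoxy-4,6-bis(methoxymethoxy)phenyl]ethan-1-one | CC(=O)c1c(OCOC)cc(OCOC)c(C/C=C(\C)CCC=C(C)C)c1OC
F5 | step 6 | 4-(methoxymethoxy)benzaldehyde | O=Cc1ccc(OCOC)cc1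
F6 | step 7 | (2E)-1-{3-geranyl-2-hydroxy-4,6-bis[(triisopropylsilyl)oxy]phenyl}-3-[4-(methoxymethoxy)phenyl]prop-2-en-1-one | O=C(/C=C/c1ccc(OCOC)cc1)c1c(O)c(C/C=C(\C)CCC=C(C)C)c(O[Si](C(C)C)(C(C)C)C(C)C)cc1O[Si](C(C)C)(C(C)C)C(C)C
F7 | step 7 | (2E)-1-{3-geranyl-2-methoxy-4,6-bis[(triisopropylsilyl)oxy]phenyl}-3-[4-(methoxymethoxy)phenyl]prop-2-en-1-one | O=C(/C=C/c1ccc(OCOC)cc1)c1c(OC)c(C/C=C(\C)CCC=C(C)C)c(O[Si](C(C)C)(C(C)C)C(C)C)cc1O[Si](C(C)C)(C(C)C)C(C)C
F8 | step 7 | (2E)-1-(3-geranyl-4,6-dihydroxy-2-methoxyphenyl)-3-[4-(methoxymethoxy)phenyl]prop-2-en-1-one | O=C(/C=C/c1ccc(OCOC)cc1)c1c(OC)c(C/C=C(\C)CCC=C(C)C)c(O)cc1O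
F9 | step 9 | racemic trans-[3-geranyl-2-methoxy-4,6-bis(methoxymethoxy)phenyl]{3-[4-(methoxymethoxy)phenyl]oxiran-2-yl}methanone (both enantiomers) | COCOc1cc(OCOC)c(C(=O)[C@@H]2O[C@H]2c2ccc(OCOC)cc2)c(OC)c1C/C=C(\C)CCC=C(C)C.COCOc1cc(OCOC)c(C(=O)[C@H]2O[C@@H]2c2ccc(OCOC)cc2)c(OC)c1C/C=C(\C)CCC=C(C)C
F10 | step 9 | [3-geranyl-2-methoxy-4,6-bis(methoxymethoxy)phenyl]{(2S,3R)-3-[4-(methoxymethoxy)phenyl]oxiran-2-yl}methanone | COCOc1cc(OCOC)c(C(=O)[C@H]2O[C@@H]2c2ccc(OCOC)cc2)c(OC)c1C/C=C(\C)CCC=C(C)C
F11 | step 10 | (2S)-3-(benzylsulfanyl)-1-[3-geranyl-2-methoxy-4,6-bis(methoxymethoxy)phenyl]-2-hydroxy-3-[4-(methoxymethoxy)phenyl]propan-1-one (C3 epimers) | COCOc1cc(OCOC)c(C(=O)[C@H](O)C(SCc2ccccc2)c2ccc(OCOC)cc2)c(OC)c1C/C=C(\C)CCC=C(C)C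
F12 | step 10 | (2S)-3-(benzylsulfanyl)-1-(3-geranyl-4,6-dihydroxy-2-methoxyphenyl)-2-hydroxy-3-(4-hydroxyphenyl)propan-1-one (C3 epimers) | COc1c(C/C=C(\C)CCC=C(C)C)c(O)cc(O)c1C(=O)[C@H](O)C(SCc1ccccc1)c1ccc(O)cc1
F13 | step 5 | (2E)-3-[4-(methoxymethoxy)phenyl]prop-2-enal | O=C/C=C/c1ccc(OCOC)cc1
F14 | step 5 | methyl (8E)-2-geranyl-7-hydroxy-9-[4-(methoxymethoxy)phenyl]-3,5-dioxonon-8-enoate (stereoisomers) | COC(=O)C(C/C=C(\C)CCC=C(C)C)C(=O)CC(=O)CC(O)/C=C/c1ccc(OCOC)cc1
A1 | alternative 1 | (2R,3R)-1-[3-geranyl-2-methoxy-6-(methoxymethoxy)-4-(triisopropylsilyloxy)phenyl]-2,3-dihydroxy-3-[4-(triisopropylsilyloxy)phenyl]propan-1-one | COc1c(C/C=C(\C)CCC=C(C)C)c(O[Si](C(C)C)(C(C)C)C(C)C)cc(OCOC)c1C(=O)[C@H](O)[C@@H](c1ccc(O[Si](C(C)C)(C(C)C)C(C)C)cc1)O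
A2 | alternative 1 | 2-diazo-1-[3-geranyl-2-methoxy-6-(methoxymethoxy)-4-(triisopropylsilyloxy)phenyl]ethan-1-one | COc1c(C/C=C(\C)CCC=C(C)C)c(O[Si](C(C)C)(C(C)C)C(C)C)cc(OCOC)c1C(=O)C=[N+]=[N-]
A3 | alternative 1 | 4-(triisopropylsilyloxy)benzaldehyde | O=Cc1ccc(O[Si](C(C)C)(C(C)C)C(C)C)cc1
A4 | alternative 1 | water | O
A5 | alternative 2 | 2,3-trans-3-acetoxy-6-geranyl-4,5-dimethoxy-7-(triisopropylsilyloxy)-2-[4-(triisopropylsilyloxy)phenyl]chroman (C4 epimers) | COc1c(C/C=C(\C)CCC=C(C)C)c(O[Si](C(C)C)(C(C)C)C(C)C)cc2c1C(OC)[C@H](OC(C)=O)[C@@H](c1ccc(O[Si](C(C)C)(C(C)C)C(C)C)cc1)O2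
A6 | alternative 2 | 3-geranyl-6-hydroxy-2-methoxy-4-(triisopropylsilyloxy)benzaldehyde | COc1c(C/C=C(\C)CCC=C(C)C)c(O[Si](C(C)C)(C(C)C)C(C)C)cc(O)c1C=O
A7 | alternative 2 | trimethyl orthoformate | COC(OC)OC
A8 | alternative 2 | (E)-2-[4-(triisopropylsilyloxy)phenyl]ethenyl acetate | CC(=O)O/C=C/c1ccc(O[Si](C(C)C)(C(C)C)C(C)C)cc1
A9 | alternative 3 | 4-geranyl-3-methoxy-5-(triisopropylsilyloxy)phenol | COc1cc(O)cc(O[Si](C(C)C)(C(C)C)C(C)C)c1C/C=C(\C)CCC=C(C)C
A10 | alternative 3 | (6E)-4-diazo-2-methoxy-7,11-dimethyldodeca-1,6,10-trien-3-one | C=C(OC)C(=O)C(=[N+]=[N-])C/C=C(\C)CCC=C(C)C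
A11 | alternative 3 | (triisopropylsilyloxy)ethyne | C#CO[Si](C(C)C)(C(C)C)C(C)C
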